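**Plan**
- Retrosynthesis: the C12–C13 bond of the side chain is cut first (B-alkyl Suzuki coupling), then the C7=C8 olefin is traced back to a C7 ketone (enol triflate reduction), then the decalin is cut at C5–C10 and C8–C9 in one operation.
- Enabling feature: ring B (C5–C10) is a cyclohexene whose C7=C8 olefin lies one position from the C6=C7 olefin that a [4+2] addition of a diene C5=C6–C7=C8 to a dienophile C9=C10 leaves. With a silyloxy group on C7 the adduct is a C6=C7 silyl enol ether, a masked C7 ketone from which C7=C8 is reached; the C1–C4 chain is the tether that becomes ring A, and C11 at the ester level activates C9=C10.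
- Forward: an acyclic triene is built from (S)-lactaldehyde (Claisen rearrangement, vinylogous Mukaiyama aldol, cross-metathesis); rings A and B close together in an intramolecular Diels–Alder reaction; then the olefin is relocated, the side chain coupled and the acetate installed.
- Stereochemistry: C4 comes from lactate by 1,3-chirality transfer in the Claisen step; C2 is catalyst-controlled; C5, C9 and C10 arise in the cycloaddition (E-dienophile, endo ester, equatorial C2 silyloxy group); the side-chain E-olefin comes from syn-hydrozirconation.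
- Helpers taken out again: the C7 oxygen (as triflate), the lactate carbinol carbon (lost as propene), and the PMB and TBS groups.

Key step: step 10

Remark: the target is read as 19-acetoxylabda-7,13E-diene-2α,15-diol of the normal series (10β-CH3, 5α-H). Ring positions use labdane numbering (C11 on C9, C17 = CH3 on C8, C18/C19 = 4α-CH3/4β-CH2O, C20 = CH3 on C10); β is the face of C20.
Remark: the C8 centre of compounds 18–22 is written 8β, as the endo transition state should give; it becomes sp2 in step 14, so its configuration is immaterial.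

Step 1
Reactants: 1 (S)-2-(tert-butyldimethylsilyloxy)propanal; 2 ethyl 2-(triphenylphosphoranylidene)propanoate
Product: 3 ethyl (2E,4S)-4-(tert-butyldimethylsilyloxy)-2-methylpent-2-enoate
Conditions: CH2Cl2, 23 °C
Reagents that add atoms: none
Why: Wittig olefination with a stabilised α-methyl ylide should give the E-trisubstituted enoate, and the lactate centre is carried through unchanged under these neutral conditions.

Step 2
Reactants: 3 ethyl (2E,4S)-4-(tert-butyldimethylsilyloxy)-2-methylpent-2-enoate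
Product: 4 (2E,4S)-4-(tert-butyldimethylsilyloxy)-2-methylpent-2-en-1-ol
Conditions: i-Bu2AlH, CH2Cl2, −78 °C; aq potassium sodium tartrate
Reagents that add atoms: none
Why: 1,2-Reduction of the enoate by the aluminium hydride leaves olefin geometry and silyl ether untouched.

Step 3
Reactants: 4 (2E,4S)-4-(tert-butyldimethylsilyloxy)-2-methylpent-2-en-1-ol
Product: 5 tert-butyl{[(2S,3E)-5-(4-methoxybenzyloxy)-4-methylpent-3-en-2-yl]oxy}dimethylsilane
Conditions: NaH, 4-methoxybenzyl chloride, Bu4NI (cat.), THF–DMF, 0 to 23 °C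
Reagents that add atoms: 4-methoxybenzyl chloride, COc1ccc(CCl)cc1
Why: Williamson etherification of the primary allylic alkoxide installs a PMB ether that can later be removed oxidatively beside olefins and silyl ethers.

Step 4
Reactants: 5 tert-butyl{[(2S,3E)-5-(4-methoxybenzyloxy)-4-methylpent-3-en-2-yl]oxy}dimethylsilane
Product: 6 (2S,3E)-5-(4-methoxybenzyloxy)-4-methylpent-3-en-2-ol
Conditions: Bu4NF, THF, 0 to 23 °C
Reagents that add atoms: none
Why: Fluoride-mediated desilylation frees the secondary allylic carbinol that steers the next step.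

Step 5
Reactants: 6 (2S,3E)-5-(4-methoxybenzyloxy)-4-methylpent-3-en-2-ol; 7 ethyl vinyl ether
Product: 9 (3S,4E)-3-[(4-methoxybenzyloxy)methyl]-3-methylhex-4-enal, via allyl vinyl ether 8 (not isolated)
Conditions: Hg(OAc)2 (cat.), ethyl vinyl ether, reflux; concentrate; PhMe, 160 °C, sealed tube
Reagents that add atoms: none
Why: Transfer vinylation then Claisen rearrangement through a chair transition state with the carbinol methyl equatorial should pass the C–O chirality suprafacially to the new quaternary carbon (S, the future C4) and give the E-propenyl group.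

Step 6
Reactants: 10 methyl 3-methylbut-2-enoate
Product: 12 tert-butyl[(1-methoxy-3-methylbuta-1,3-dien-1-yl)oxy]dimethylsilane, via lithium dienolate 11 (not isolated)
Conditions: LiN(i-Pr)2, THF–DMPU, −78 °C; then t-BuMe2SiCl
Reagents that add atoms: tert-butyldimethylsilyl chloride, CC(C)(C)[Si](C)(C)Cl
Why: γ-Deprotonation of the senecioate and O-silylation give the silyl dienol ether, whose ketene acetal geometry is of no consequence.

Step 7
Reactants: 9 (3S,4E)-3-[(4-methoxybenzyloxy)methyl]-3-methylhex-4-enal; 12 tert-butyl[(1-methoxy-3-methylbuta-1,3-dien-1-yl)oxy]dimethylsilane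
Product: 13 methyl (2E,5R,7S,8E)-5-hydroxy-7-[(4-methoxybenzyloxy)methyl]-3,7-dimethyldeca-2,8-dienoate
Conditions: SiCl4, (R,R)-binaphthyldiamine-derived bisphosphoramide (5 mol %), i-Pr2NEt (cat.), CH2Cl2, −72 °C; aq KF/NaHCO3
Reagents that add atoms: none
Why: Lewis base-activated SiCl4 vinylogous Mukaiyama aldol: γ-attack of the dienolate through an open transition state should give the E-enoate, and the catalyst antipode is chosen for Re-face addition (taken here as R,R) to set the 5R carbinol (the future C2), on which the remote quaternary centre has no useful influence.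

Step 8
Reactants: 13 methyl (2E,5R,7S,8E)-5-hydroxy-7-[(4-methoxybenzyloxy)methyl]-3,7-dimethyldeca-2,8-dienoate
Product: 14 methyl (2E,5R,7S,8E)-5-(tert-butyldimethylsilyloxy)-7-[(4-methoxybenzyloxy)methyl]-3,7-dimethyldeca-2,8-dienoate
Conditions: t-BuMe2SiCl, imidazole, DMF, 23 °C
Reagents that add atoms: tert-butyldimethylsilyl chloride, CC(C)(C)[Si](C)(C)Cl
Why: Silylation protects the carbinol before the enone is made and provides the bulky group that controls the diene face in step 10.

Step 9
Reactants: 14 methyl (2E,5R,7S,8E)-5-(tert-butyldimethylsilyloxy)-7-[(4-methoxybenzyloxy)methyl]-3,7-dimethyldeca-2,8-dienoate; 15 pent-1-en-3-one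
Product: 16 methyl (2E,5R,7S,8E)-5-(tert-butyldimethylsilyloxy)-7-[(4-methoxybenzyloxy)methyl]-3,7-dimethyl-10-oxododeca-2,8-dienoate
Conditions: second-generation Hoveyda–Grubbs catalyst RuCl2(H2IMes)(=CH-C6H4-2-O-i-Pr) (10 mol %), pent-1-en-3-one (5 equiv), CH2Cl2, 40 °C
Reagents that add atoms: none
Why: Olefin cross-metathesis between the hindered propenyl group (which does not homodimerise) and the electron-poor vinyl ketone should give the E-enone, while the conjugated trisubstituted enoate is inert.

Step 10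
Reactants: 16 methyl (2E,5R,7S,8E)-5-(tert-butyldimethylsilyloxy)-7-[(4-methoxybenzyloxy)methyl]-3,7-dimethyl-10-oxododeca-2,8-dienoate
Product: 18 trans-decalin cycloadduct (2α-OTBS; 4α-CH3; 4β-CH2OPMB; 5α-H; C6=C7 enol ether with 7-OTBS; 8β-CH3; 9β-CO2Me; 10β-CH3), via silyl dienol ether 17 (not isolated)
Conditions: t-BuMe2SiOTf, Et3N, CH2Cl2, −78 to 0 °C; aq NaHCO3 wash, concentrate; PhMe (0.01 M), BHT (cat.), 180 °C, sealed tube
Reagents that add atoms: tert-butyldimethylsilyl trifluoromethanesulfonate, CC(C)(C)[Si](C)(C)OS(=O)(=O)C(F)(F)F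
Why: Soft enolisation of the ethyl ketone gives the (Z)-2-silyloxy diene 17, and heating brings about a concerted, suprafacial intramolecular Diels–Alder reaction of this 1,7,9-decatriene that forms C5–C10 and C8–C9 together (closest known type: thermal cyclisation of silyloxy-substituted trienoates and the silyl triflate–amine enone/enoate annulations used for terpenoid decalins). Ring A closes as a six-membered ring through the C1–C4 tether held in a chair, ring B is the cyclohexene made by the [4+2] addition itself, and the tether permits only this regiochemistry. The E-enoate places the C10 methyl and the C9 ester cis, the endo orientation of the ester (tether anti) gives the trans C5/C10 fusion, and the Z enol ether fixes the transient C8 centre. The diene face is chosen by the C2 and C4 centres: in the favoured chair the C2 silyloxy group and the C4 methyl are equatorial and only CH2OPMB is axial, whereas addition to the other face would put OTBS, the C4 methyl and the C10 methyl in mutual 1,3-diaxial positions. The step needs endo over exo and one π-face; the first rests on the usual endo preference of a terminally activated E-dienophile and is the less secure, the second on the equatorial preference of the bulky silyloxy group. The quaternary C4 centre adds a gem-dialkyl effect that should help the rate.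

Step 11
Reactants: 18 trans-decalin cycloadduct (9β-CO2Me)
Product: 19 primary alcohol (9β-CH2OH; otherwise as 18)
Conditions: i-Bu2AlH, CH2Cl2, −78 to −20 °C; aq potassium sodium tartrate
Reagents that add atoms: none
Why: Hydride reduction of the hindered ester proceeds while the silyl enol ether keeps the ring B ketone masked.

Step 12
Reactants: 19 primary alcohol (9β-CH2OH)
Product: 20 aldehyde (9β-CHO; otherwise as 18)
Conditions: (Pr4N)(RuO4) (5 mol %), N-methylmorpholine N-oxide, 4 Å molecular sieves, CH2Cl2, 23 °C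
Reagents that add atoms: none
Why: Ley–Griffith oxidation under neutral conditions should give the aldehyde without harming the silyl enol ether or epimerising C9, where the equatorial formyl group is the stable epimer.

Step 13
Reactants: 20 aldehyde (9β-CHO)
Product: 22 vinyl ketone (9β-CH=CH2; C7 ketone; 8β-CH3; otherwise as 18), via vinyl silyl enol ether 21 (not isolated)
Conditions: Ph3PCH3Br, KN(SiMe3)2, THF, −78 to 0 °C; then 0.5 M HCl (aq), THF, 0 to 23 °C
Reagents that add atoms: methyltriphenylphosphonium bromide, C[P+](c1ccccc1)(c1ccccc1)c1ccccc1.[Br-]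
Why: Wittig methylenation of the hindered aldehyde is followed by mild acid hydrolysis of the silyl enol ether (protonation at C6), which the secondary alkyl TBS ether should outlast.

Step 14
Reactants: 22 vinyl ketone
Product: 24 C7=C8 enol triflate (7-OTf; 9β-CH=CH2; otherwise as 18), via lithium enolate 23 (not isolated)
Conditions: LiN(SiMe3)2 (0.95 equiv), THF, −78 to 23 °C, 2 h; then N-(5-chloro-2-pyridyl)bis(trifluoromethanesulfonimide), −78 to 23 °C
Reagents that add atoms: N-(5-chloro-2-pyridyl)bis(trifluoromethanesulfonimide), O=S(=O)(N(c1ccc(Cl)cn1)S(=O)(=O)C(F)(F)F)C(F)(F)F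
Why: With a slight excess of ketone the lithium enolates equilibrate (House conditions) to the more substituted C7=C8 enolate, which also relieves the 1,3-diaxial C17/C20 methyl interaction, and O-sulfonylation traps it.

Step 15
Reactants: 24 C7=C8 enol triflate
Product: 25 diene (C7=C8 olefin with H on C7; 9β-CH=CH2; 2α-OTBS; 4β-CH2OPMB)
Conditions: Pd(OAc)2 (5 mol %), PPh3, HCO2H, Bu3N, DMF, 60 °C
Reagents that add atoms: none
Why: Formate reduction of the vinyl triflate (oxidative addition to zerovalent palladium, formate exchange, decarboxylation, reductive elimination) replaces OTf by H without moving the olefin.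

Step 16
Reactants: 26 but-2-yn-1-ol
Product: 27 tert-butyl(but-2-yn-1-yloxy)dimethylsilane
Conditions: t-BuMe2SiCl, imidazole, CH2Cl2, 23 °C
Reagents that add atoms: tert-butyldimethylsilyl chloride, CC(C)(C)[Si](C)(C)Cl
Why: Standard silylation of the primary alcohol.

Step 17
Reactants: 27 tert-butyl(but-2-yn-1-yloxy)dimethylsilane
Product: 29 (E)-tert-butyl[(3-iodobut-2-en-1-yl)oxy]dimethylsilane, via alkenylzirconocene 28 (not isolated)
Conditions: Cp2Zr(H)Cl (1.5 equiv), THF, 50 °C; then I2, 0 °C
Reagents that add atoms: iodine, II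
Why: Hydrozirconation is a syn addition in which, after equilibration with excess reagent, zirconium should sit on the alkyne carbon remote from the silyloxymethyl group, and iodinolysis with retention gives the E-iodide.

Step 18
Reactants: 25 diene (9β-CH=CH2); 29 (E)-tert-butyl[(3-iodobut-2-en-1-yl)oxy]dimethylsilane
Product: 31 19-(4-methoxybenzyloxy)-2α,15-bis(tert-butyldimethylsilyloxy)labda-7,13E-diene, via alkylborane 30 (not isolated)
Conditions: 9-BBN-H dimer, THF, 0 to 23 °C; then 29, Pd(dppf)Cl2 (5 mol %), AsPh3, Cs2CO3, DMF–H2O, 23 °C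
Reagents that add atoms: none
Why: B-alkyl Suzuki–Miyaura coupling: 9-BBN adds anti-Markovnikov only to the monosubstituted vinyl group, and the sp3–sp2 coupling keeps the E geometry of the iodide.

Step 19
Reactants: 31 19-(4-methoxybenzyloxy)-2α,15-bis(tert-butyldimethylsilyloxy)labda-7,13E-diene
Product: 32 2α,15-bis(tert-butyldimethylsilyloxy)labda-7,13E-dien-19-ol
Conditions: DDQ, CH2Cl2–pH 7 buffer, 0 °C
Reagents that add atoms: none
Why: Oxidative PMB cleavage (benzylic hydride abstraction, then hydrolysis) should spare the silyl ethers and the trisubstituted olefins under buffered conditions.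

Step 20
Reactants: 32 2α,15-bis(tert-butyldimethylsilyloxy)labda-7,13E-dien-19-ol
Product: 33 19-acetoxy-2α,15-bis(tert-butyldimethylsilyloxy)labda-7,13E-diene
Conditions: Ac2O, pyridine, DMAP (cat.), CH2Cl2, 23 °C
Reagents that add atoms: acetic anhydride, CC(=O)OC(C)=O
Why: DMAP-catalysed acylation of the only free hydroxyl group.

Step 21
Reactants: 33 19-acetoxy-2α,15-bis(tert-butyldimethylsilyloxy)labda-7,13E-diene
Product: 34 19-acetoxylabda-7,13E-diene-2α,15-diol (target)
Conditions: HF·pyridine, pyridine, THF, 0 to 23 °C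
Reagents that add atoms: none
Why: Fluoride desilylation of both TBS ethers under slightly acidic conditions should neither cleave nor migrate the acetate.

**Compound list**
1 | (S)-2-(tert-butyldimethylsilyloxy)propanal | C[C@H](O[Si](C)(C)C(C)(C)C)C=O | starting material
2 | ethyl 2-(triphenylphosphoranylidene)propanoate | CCOC(=O)C(C)=P(c1ccccc1)(c1ccccc1)c1ccccc1 | starting material
3 | ethyl (2E,4S)-4-(tert-butyldimethylsilyloxy)-2-methylpent-2-enoate | C[C@H](O[Si](C)(C)C(C)(C)C)/C=C(\C)C(=O)OCC | intermediate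
4 | (2E,4S)-4-(tert-butyldimethylsilyloxy)-2-methylpent-2-en-1-ol | C[C@H](O[Si](C)(C)C(C)(C)C)/C=C(\C)CO | intermediate
5 | tert-butyl{[(2S,3E)-5-(4-methoxybenzyloxy)-4-methylpent-3-en-2-yl]oxy}dimethylsilane | C[C@H](O[Si](C)(C)C(C)(C)C)/C=C(\C)COCc1ccc(OC)cc1 | intermediate
6 | (2S,3E)-5-(4-methoxybenzyloxy)-4-methylpent-3-en-2-ol | C[C@H](O)/C=C(\C)COCc1ccc(OC)cc1 | intermediate
7 | ethyl vinyl ether | C=COCC | starting material
8 | allyl vinyl ether of 6 (O-vinyl on the carbinol) | C[C@H](OC=C)/C=C(\C)COCc1ccc(OC)cc1 | intermediate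
9 | (3S,4E)-3-[(4-methoxybenzyloxy)methyl]-3-methylhex-4-enal | O=CC[C@](C)(COCc1ccc(OC)cc1)/C=C/C | intermediate
10 | methyl 3-methylbut-2-enoate | CC(C)=CC(=O)OC | starting material
11 | lithium dienolate of 10 | C=C(C)C=C(OC)[O-].[Li+] | intermediate
12 | tert-butyl[(1-methoxy-3-methylbuta-1,3-dien-1-yl)oxy]dimethylsilane (ketene acetal geometry not defined) | C=C(C)C=C(OC)O[Si](C)(C)C(C)(C)C | intermediate
13 | methyl (2E,5R,7S,8E)-5-hydroxy-7-[(4-methoxybenzyloxy)methyl]-3,7-dimethyldeca-2,8-dienoate | COC(=O)/C=C(\C)C[C@@H](O)C[C@](C)(COCc1ccc(OC)cc1)/C=C/C | intermediate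
14 | methyl (2E,5R,7S,8E)-5-(tert-butyldimethylsilyloxy)-7-[(4-methoxybenzyloxy)methyl]-3,7-dimethyldeca-2,8-dienoate | COC(=O)/C=C(\C)C[C@@H](O[Si](C)(C)C(C)(C)C)C[C@](C)(COCc1ccc(OC)cc1)/C=C/C | intermediate
15 | pent-1-en-3-one | CCC(=O)C=C | starting material
16 | methyl (2E,5R,7S,8E)-5-(tert-butyldimethylsilyloxy)-7-[(4-methoxybenzyloxy)methyl]-3,7-dimethyl-10-oxododeca-2,8-dienoate | COC(=O)/C=C(\C)C[C@@H](O[Si](C)(C)C(C)(C)C)C[C@](C)(COCc1ccc(OC)cc1)/C=C/C(=O)CC | intermediate
17 | methyl (2E,5R,7S,8E,10Z)-5,10-bis(tert-butyldimethylsilyloxy)-7-[(4-methoxybenzyloxy)methyl]-3,7-dimethyldodeca-2,8,10-trienoate | COC(=O)/C=C(\C)C[C@@H](O[Si](C)(C)C(C)(C)C)C[C@](C)(COCc1ccc(OC)cc1)/C=C/C(O[Si](C)(C)C(C)(C)C)=C/C | intermediate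
18 | trans-decalin cycloadduct: 2α-OTBS, 4α-CH3, 4β-CH2OPMB, 5α-H, C6=C7 silyl enol ether (7-OTBS), 8β-CH3, 9β-CO2Me, 10β-CH3 | COc1ccc(COC[C@@]2(C)C[C@H](O[Si](C)(C)C(C)(C)C)C[C@]3(C)[C@@H](C(=O)OC)[C@@H](C)C(O[Si](C)(C)C(C)(C)C)=C[C@@H]23)cc1 | intermediate
19 | primary alcohol: as 18 with 9β-CH2OH | COc1ccc(COC[C@@]2(C)C[C@H](O[Si](C)(C)C(C)(C)C)C[C@]3(C)[C@@H](CO)[C@@H](C)C(O[Si](C)(C)C(C)(C)C)=C[C@@H]23)cc1 | intermediate
20 | aldehyde: as 18 with 9β-CHO | COc1ccc(COC[C@@]2(C)C[C@H](O[Si](C)(C)C(C)(C)C)C[C@]3(C)[C@@H](C=O)[C@@H](C)C(O[Si](C)(C)C(C)(C)C)=C[C@@H]23)cc1 | intermediate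
21 | vinyl silyl enol ether: as 18 with 9β-CH=CH2 | COc1ccc(COC[C@@]2(C)C[C@H](O[Si](C)(C)C(C)(C)C)C[C@]3(C)[C@@H](C=C)[C@@H](C)C(O[Si](C)(C)C(C)(C)C)=C[C@@H]23)cc1 | intermediate
22 | vinyl ketone: 2α-OTBS, 4β-CH2OPMB, C7 ketone, 8β-CH3, 9β-CH=CH2 | COc1ccc(COC[C@@]2(C)C[C@H](O[Si](C)(C)C(C)(C)C)C[C@]3(C)[C@@H](C=C)[C@@H](C)C(=O)C[C@@H]23)cc1 | intermediate
23 | lithium C7=C8 enolate of 22 | COc1ccc(COC[C@@]2(C)C[C@H](O[Si](C)(C)C(C)(C)C)C[C@]3(C)[C@@H](C=C)C(C)=C([O-])C[C@@H]23)cc1.[Li+] | intermediate
24 | C7=C8 enol triflate (7-OTf, 8-CH3, 9β-CH=CH2) | COc1ccc(COC[C@@]2(C)C[C@H](O[Si](C)(C)C(C)(C)C)C[C@]3(C)[C@@H](C=C)C(C)=C(OS(=O)(=O)C(F)(F)F)C[C@@H]23)cc1 | intermediate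
25 | diene: 2α-OTBS, 4β-CH2OPMB, C7=C8 olefin, 9β-CH=CH2 | COc1ccc(COC[C@@]2(C)C[C@H](O[Si](C)(C)C(C)(C)C)C[C@]3(C)[C@@H](C=C)C(C)=CC[C@@H]23)cc1 | intermediate
26 | but-2-yn-1-ol | CC#CCO | starting material
27 | tert-butyl(but-2-yn-1-yloxy)dimethylsilane | CC#CCO[Si](C)(C)C(C)(C)C | intermediate
28 | (E)-alkenyl(chloro)zirconocene (Zr on C3 of the butenyl silyl ether) | Cl[Zr](C1C=CC=C1)(C1C=CC=C1)/C(C)=C/CO[Si](C)(C)C(C)(C)C | intermediate
29 | (E)-tert-butyl[(3-iodobut-2-en-1-yl)oxy]dimethylsilane | I/C(C)=C/CO[Si](C)(C)C(C)(C)C | intermediate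
30 | alkylborane: as 25 with 9β-CH2CH2-(9-BBN) | COc1ccc(COC[C@@]2(C)C[C@H](O[Si](C)(C)C(C)(C)C)C[C@]3(C)[C@@H](CCB4C5CCCC4CCC5)C(C)=CC[C@@H]23)cc1 | intermediate
31 | 19-(4-methoxybenzyloxy)-2α,15-bis(tert-butyldimethylsilyloxy)labda-7,13E-diene | COc1ccc(COC[C@@]2(C)C[C@H](O[Si](C)(C)C(C)(C)C)C[C@]3(C)[C@@H](CC/C(C)=C/CO[Si](C)(C)C(C)(C)C)C(C)=CC[C@@H]23)cc1 | intermediate
32 | 2α,15-bis(tert-butyldimethylsilyloxy)labda-7,13E-dien-19-ol | OC[C@@]1(C)C[C@H](O[Si](C)(C)C(C)(C)C)C[C@]2(C)[C@@H](CC/C(C)=C/CO[Si](C)(C)C(C)(C)C)C(C)=CC[C@@H]12 | intermediate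
33 | 19-acetoxy-2α,15-bis(tert-butyldimethylsilyloxy)labda-7,13E-diene | CC(=O)OC[C@@]1(C)C[C@H](O[Si](C)(C)C(C)(C)C)C[C@]2(C)[C@@H](CC/C(C)=C/CO[Si](C)(C)C(C)(C)C)C(C)=CC[C@@H]12 | intermediate
34 | 19-acetoxylabda-7,13E-diene-2α,15-diol | CC(=O)OC[C@@]1(C)C[C@H](O)C[C@]2(C)[C@@H](CC/C(C)=C/CO)C(C)=CC[C@@H]12 | target

**Totals**
Total steps: 21. Longest linear sequence: 18 (steps 1–5, 7–15, 18–21).

**Steps most likely to fail**

Step 10. The thermal cycloaddition may be sluggish, because the dienophile is a trisubstituted enoate and the C7 silyloxy group, forced by the tether into a 1,3-relation to the ester, adds little activation. The endo/exo preference that decides the ring fusion may also be weak, so that cis-fused material forms alongside. Fallback: triene 17 is isolated (chromatography on triethylamine-deactivated silica) and its enoate is reduced with i-Bu2AlH (CH2Cl2, −78 °C) to the allylic alcohol F1, which is oxidised with MnO2 (CH2Cl2, 23 °C) to the enal F2. The enal is a much better dienophile, so the intramolecular Diels–Alder reaction should run at 60–100 °C in toluene, where the endo preference of the formyl group counts for more. It gives aldehyde 20 directly, so steps 11 and 12 fall away.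

Step 14. Enolate equilibration may be incomplete, so that sulfonylation takes place on the C6 side and the olefin ends up at C6=C7. Fallback: ketone 22 is treated with i-Pr2NMgBr, Me3SiCl, Et3N and HMPA in Et2O, conditions known to give thermodynamic enol silanes, to form the C7=C8 trimethylsilyl enol ether F3, which can be separated from any C6=C7 isomer. MeLi (THF, 0 °C) then releases the lithium enolate regiospecifically, and the pyridyl triflimide converts it into triflate 24.

Step 7. Turnover of the Lewis base–SiCl4 system may be low with a β-quaternary aliphatic aldehyde, and enantioface selectivity may erode, which would show as the C5 epimer of 13. Fallback: aldehyde 9 is propargylated with allenylboronic acid pinacol ester under chiral BINOL-phosphoric acid catalysis (catalyst antipode chosen for the 4R alcohol) to the homopropargylic alcohol F4, which is silylated (t-BuMe2SiCl, imidazole) to the silyl ether F5. Carboalumination of the terminal alkyne (Me3Al, Cp2ZrCl2, CH2Cl2) and trapping of the alkenylalane with methyl chloroformate then give enoate 14, with the E geometry fixed by syn-carbometalation.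

**Further compounds**
F1 | step 10 | (2E,5R,7S,8E,10Z)-5,10-bis(tert-butyldimethylsilyloxy)-7-[(4-methoxybenzyloxy)methyl]-3,7-dimethyldodeca-2,8,10-trien-1-ol | OC/C=C(\C)C[C@@H](O[Si](C)(C)C(C)(C)C)C[C@](C)(COCc1ccc(OC)cc1)/C=C/C(O[Si](C)(C)C(C)(C)C)=C/C
F2 | step 10 | (2E,5R,7S,8E,10Z)-5,10-bis(tert-butyldimethylsilyloxy)-7-[(4-methoxybenzyloxy)methyl]-3,7-dimethyldodeca-2,8,10-trienal | O=C/C=C(\C)C[C@@H](O[Si](C)(C)C(C)(C)C)C[C@](C)(COCc1ccc(OC)cc1)/C=C/C(O[Si](C)(C)C(C)(C)C)=C/C
F3 | step 14 | C7=C8 trimethylsilyl enol ether of 22 | COc1ccc(COC[C@@]2(C)C[C@H](O[Si](C)(C)C(C)(C)C)C[C@]3(C)[C@@H](C=C)C(C)=C(O[Si](C)(C)C)C[C@@H]23)cc1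
F4 | step 7 | (4R,6S,7E)-6-[(4-methoxybenzyloxy)methyl]-6-methylnon-7-en-1-yn-4-ol | C#CC[C@@H](O)C[C@](C)(COCc1ccc(OC)cc1)/C=C/C
F5 | step 7 | tert-butyldimethylsilyl ether of F4 | C#CC[C@@H](O[Si](C)(C)C(C)(C)C)C[C@](C)(COCc1ccc(OC)cc1)/C=C/C
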